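**Strategy.** Everything rests on cutting ring A at C5–C10 and ring B at C8–C9, an intramolecular Diels–Alder reaction of an acyclic trienal. Ring B carries oxygen at C6 and C8 with C7 between them; this is read as a 4-methoxy-2-silyloxy diene (C5=C6–C7=C8). The cis pair C20 methyl/C11 at C10/C9 is read as an (E)-enal from methyl geranate, and the C4 gem-dimethyl group as a tertiary chloride that joins the two halves by SN1 alkylation. One catalysed cycloaddition closes ring A together with ring B, sets C5, C9 and C10, and delivers O6, a latent O8 and the C11 aldehyde; no ring is closed afterwards.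

Key step: step 7

Remark: labdane numbering (C1–C20) is used for atoms in all compounds, also the acyclic ones; "drimane" means the 4,4,8,10-tetramethyldecalin core with C11 on C9.
Assumption: the (R)-binaphthoxide complex of step 10 delivers CH2 to the Si face of the C13 ketone; where the sense is opposite, the enantiomeric catalyst is used. In step 7 whichever enantiomer of the oxazaborolidinium catalyst leaves the Re face of C10 open is taken.

Step 1
Reactants: 1 (E)-4-methoxypent-3-en-2-one
Product: 3 (E)-4-methoxy-2-(trimethylsilyloxy)penta-1,3-diene, via lithium dienolate 2 (not isolated)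
Conditions: LiN(i-Pr)2, THF, −78 °C; Me3SiCl, −78 → 0 °C
Reagents that add atoms: chlorotrimethylsilane, C[Si](C)(C)Cl
Why: Kinetic α′-deprotonation of the vinylogous ester at the methyl ketone carbon (C5) and O-silylation of the cross-conjugated enolate should give the 1-methoxy-3-silyloxy diene; no stereocenter is formed.

Step 2
Reactants: 4 methyl (2E)-3,7-dimethylocta-2,6-dienoate (methyl geranate)
Product: 5 methyl (2E)-7-chloro-3,7-dimethyloct-2-enoate
Conditions: HCl (gas), CH2Cl2, −20 °C
Reagents that add atoms: hydrogen chloride, Cl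
Why: Markovnikov hydrochlorination should occur only at the electron-rich trisubstituted C3=C4 alkene, because the C9=C10 alkene is deactivated by conjugation with the ester.

Step 3
Reactants: 5 methyl (2E)-7-chloro-3,7-dimethyloct-2-enoate; 3 (E)-4-methoxy-2-(trimethylsilyloxy)penta-1,3-diene
Product: 6 methyl (2E,10E)-11-methoxy-3,7,7-trimethyl-9-oxododeca-2,10-dienoate
Conditions: TiCl4 (1.1 equiv), CH2Cl2, −78 °C
Reagents that add atoms: none
Why: Lewis-acid-mediated SN1 α-tert-alkylation of a silyl enol ether: TiCl4 ionises the tertiary chloride and the terminal CH2 of diene 3 (C5) captures the C4 cation, which creates quaternary C4 and the C4–C5 bond and leaves the β-methoxy enone.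

Step 4
Reactants: 6 methyl (2E,10E)-11-methoxy-3,7,7-trimethyl-9-oxododeca-2,10-dienoate
Product: 8 methyl (2E,8Z,10E)-11-methoxy-3,7,7-trimethyl-9-(triisopropylsilyloxy)dodeca-2,8,10-trienoate, via lithium dienolate 7 (not isolated)
Conditions: LiN(SiMe3)2, THF, −78 °C; i-Pr3SiOSO2CF3, −78 → −20 °C
Reagents that add atoms: triisopropylsilyl trifluoromethanesulfonate, CC(C)[Si](C(C)C)(C(C)C)OS(=O)(=O)C(F)(F)F
Why: Kinetic α′-enolisation of the β-methoxy enone at C5 (the γ-protons of the enoate are less acidic) and O-silylation should give the silyl dienol ether, with the bulky C4 group cis to oxygen so that the tether sits on the outside of the diene.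

Step 5
Reactants: 8 methyl (2E,8Z,10E)-11-methoxy-3,7,7-trimethyl-9-(triisopropylsilyloxy)dodeca-2,8,10-trienoate
Product: 9 (2E,8Z,10E)-11-methoxy-3,7,7-trimethyl-9-(triisopropylsilyloxy)dodeca-2,8,10-trien-1-ol
Conditions: i-Bu2AlH (2.5 equiv), CH2Cl2, −78 °C; aqueous potassium sodium tartrate
Reagents that add atoms: none
Why: 1,2-Reduction of the enoate to the allylic alcohol by the aluminium hydride should leave the silyl and methyl enol ethers untouched.

Step 6
Reactants: 9 (2E,8Z,10E)-11-methoxy-3,7,7-trimethyl-9-(triisopropylsilyloxy)dodeca-2,8,10-trien-1-ol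
Product: 10 (2E,8Z,10E)-11-methoxy-3,7,7-trimethyl-9-(triisopropylsilyloxy)dodeca-2,8,10-trienal
Conditions: MnO2, CH2Cl2, rt
Reagents that add atoms: none
Why: Selective allylic oxidation under neutral conditions should give the (E)-enal without harming the acid-labile diene.

Step 7
Reactants: 10 (2E,8Z,10E)-11-methoxy-3,7,7-trimethyl-9-(triisopropylsilyloxy)dodeca-2,8,10-trienal
Product: 11 8β-methoxy-6-(triisopropylsilyloxy)drim-6-en-11-al (5α-H, 9β-CHO, 10β-CH3)
Conditions: 3,3-diphenyl-1-(2-methylphenyl)tetrahydro-1H,3H-pyrrolo[1,2-c][1,3,2]oxazaborole (20 mol %, enantiomer as required for 11) protonated by (CF3SO2)2NH (18 mol %), CH2Cl2, −78 → −40 °C; Et3N quench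
Reagents that add atoms: none
Why: The oxazaborolidinium ion binds the formyl group of the s-trans enal and lowers its LUMO, so that the nucleophilic diene terminus C5 adds to the electrophilic β-carbon C10 and C8 adds to C9 in a concerted but asynchronous [4+2] cycloaddition; the closest known reaction type is the chiral-Lewis-acid-catalysed type 1 intramolecular Diels–Alder reaction of (E)-deca-2,7,9-trienals bearing 2-silyloxy dienes. Ring A is closed by the C5–C10 bond in a 6-exo mode with respect to both π systems (four-carbon tether C1–C4, helped by the C4 gem-dimethyl group), and ring B is the cyclohexene of the cycloaddition (bonds C5–C10 and C8–C9). C10 is set by the catalyst, which shields one face of the enal so that C5 adds to the Re face of C10; C9 follows from the E geometry of the dienophile by suprafacial addition (CHO cis to the C10 methyl). C5 follows from the endo transition state (CHO under the diene) that gives the trans ring fusion and stays correctable once C6 is a ketone; C8 is a by-product stereocenter that is erased in step 12. The step needs regioselectivity, secured by the tether and by matched polarity (C5 nucleophilic, C10 electrophilic), and facial selectivity, which rests on the catalyst. The silyl enol ether and the 8-methoxy group of the adduct mask the later enone through steps 8–11.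

Step 8
Reactants: 11 8β-methoxy-6-(triisopropylsilyloxy)drim-6-en-11-al
Product: 12 (11E)-8β-methoxy-6-(triisopropylsilyloxy)-14,15-dinorlabda-6,11-dien-13-one
Conditions: (CH3O)2P(O)CH2C(O)CH3, LiCl, i-Pr2NEt, CH3CN, rt → 40 °C
Reagents that add atoms: dimethyl (2-oxopropyl)phosphonate, CC(=O)CP(=O)(OC)OC
Why: Horner–Wadsworth–Emmons olefination under Masamune–Roush conditions should add C12, C13 and C16 as the (E)-enone, the mild amine base limiting enolisation at C9.

Step 9
Reactants: 12 (11E)-8β-methoxy-6-(triisopropylsilyloxy)-14,15-dinorlabda-6,11-dien-13-one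
Product: 13 8β-methoxy-6-(triisopropylsilyloxy)-14,15-dinorlabd-6-en-13-one
Conditions: H2 (1 atm), Pd/C, EtOAc, Et3N (trace), rt
Reagents that add atoms: none
Why: Catalytic hydrogenation should saturate only the disubstituted enone alkene, because the ring silyl enol ether lies between C5 and the quaternary C8 and is shielded.

Step 10
Reactants: 13 8β-methoxy-6-(triisopropylsilyloxy)-14,15-dinorlabd-6-en-13-one
Product: 14 (13R)-13,14-epoxy-8β-methoxy-6-(triisopropylsilyloxy)-15-norlabd-6-ene
Conditions: (CH3)3S(O)I, NaH, THF; LaLi3[(R)-1,1′-binaphthalene-2,2′-diolate]3 (5 mol %), [2,4,6-(CH3O)3C6H2]3P=O (5 mol %), 5 Å molecular sieves, rt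
Reagents that add atoms: trimethylsulfoxonium iodide, C[S+](C)(C)=O.[I-]
Why: Catalytic asymmetric Corey–Chaykovsky epoxidation of the methyl ketone should give the 2,2-disubstituted epoxide, C13 being set by the chiral lanthanum–lithium binaphthoxide through Si-face delivery of the methylene group; the ring carries no free carbonyl at this stage.

Step 11
Reactants: 14 (13R)-13,14-epoxy-8β-methoxy-6-(triisopropylsilyloxy)-15-norlabd-6-ene
Product: 15 (13R)-8β-methoxy-6-(triisopropylsilyloxy)labda-6,14-dien-13-ol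
Conditions: (CH3)3SI, n-BuLi, THF, −10 °C → rt
Reagents that add atoms: trimethylsulfonium iodide, C[S+](C)C.[I-]
Why: Dimethylsulfonium methylide should open the epoxide at its CH2 carbon and the betaine should lose dimethyl sulfide (one-carbon homologation of an epoxide to an allylic alcohol), which gives the vinyl carbinol without touching the C13–O bond.

Step 12
Reactants: 15 (13R)-8β-methoxy-6-(triisopropylsilyloxy)labda-6,14-dien-13-ol
Product: 16 (13R)-13-hydroxylabda-7,14-dien-6-one
Conditions: Bu4NF, THF, 0 °C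
Reagents that add atoms: none
Why: Fluoride should cleave the silyl enol ether and the C6 enolate should expel the 8-methoxide (E1cB) to reveal the Δ7-6-ketone; C5, now α to the ketone, can settle in the trans-fused 5α-H form.

Step 13
Reactants: 16 (13R)-13-hydroxylabda-7,14-dien-6-one
Product: 17 (13R)-7α,8α-epoxy-13-hydroxylabd-14-en-6-one
Conditions: H2O2 (30 %), NaOH, MeOH, 0 °C
Reagents that add atoms: hydrogen peroxide, OO
Why: Weitz–Scheffer nucleophilic epoxidation of the enone should occur from the α face, away from the syn-axial C10 β-methyl group, which sets the C8–O bond α; the isolated vinyl group is inert.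

Step 14
Reactants: 17 (13R)-7α,8α-epoxy-13-hydroxylabd-14-en-6-one
Product: 19 (13R)-labd-14-ene-6α,8α,13-triol, via hydroxy ketone 18 (not isolated)
Conditions: Li, NH3/THF, −78 °C; then MeOH, −78 → −33 °C; NH4Cl
Reagents that add atoms: none
Why: Dissolving-metal reduction should first cleave the C7–O bond of the α,β-epoxy ketone (8α-OH retained) and then, with methanol as proton source, reduce the ketone under thermodynamic control to the equatorial 6α-alcohol, since a 6β-hydroxyl would be syn-axial to the C4, C8 and C10 methyl groups.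

Step 15
Reactants: 19 (13R)-labd-14-ene-6α,8α,13-triol; 20 (Z)-2-methylbut-2-enoic acid (angelic acid)
Product: 22 (13R)-8α,13-dihydroxylabd-14-en-6α-yl (Z)-2-methylbut-2-enoate, via mixed anhydride 21 (not isolated)
Conditions: 2,4,6-Cl3C6H2COCl, Et3N, toluene, rt; then 19, 80 °C
Reagents that add atoms: none
Why: Yamaguchi-type esterification through the mixed anhydride, run without a nucleophilic amine catalyst to keep the Z geometry, should acylate only the secondary 6α-hydroxyl because the two tertiary hydroxyls are too hindered.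

**Compound list**

1 | (E)-4-methoxypent-3-en-2-one | CO/C(C)=C/C(C)=O | starting material
2 | lithium (E)-4-methoxypenta-1,3-dien-2-olate | [Li+].[O-]C(=C)/C=C(\C)OC | intermediate (not isolated)
3 | (E)-4-methoxy-2-(trimethylsilyloxy)penta-1,3-diene | C=C(O[Si](C)(C)C)/C=C(\C)OC | intermediate
4 | methyl (2E)-3,7-dimethylocta-2,6-dienoate (methyl geranate) | COC(=O)/C=C(\C)CCC=C(C)C | starting material
5 | methyl (2E)-7-chloro-3,7-dimethyloct-2-enoate | COC(=O)/C=C(\C)CCCC(C)(C)Cl | intermediate
6 | methyl (2E,10E)-11-methoxy-3,7,7-trimethyl-9-oxododeca-2,10-dienoate | COC(=O)/C=C(\C)CCCC(C)(C)CC(=O)/C=C(\C)OC | intermediate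
7 | lithium (2E,8Z,10E)-1,11-dimethoxy-3,7,7-trimethyl-1-oxododeca-2,8,10-trien-9-olate | COC(=O)/C=C(\C)CCCC(C)(C)/C=C(\[O-])/C=C(\C)OC.[Li+] | intermediate (not isolated)
8 | methyl (2E,8Z,10E)-11-methoxy-3,7,7-trimethyl-9-(triisopropylsilyloxy)dodeca-2,8,10-trienoate | COC(=O)/C=C(\C)CCCC(C)(C)/C=C(\O[Si](C(C)C)(C(C)C)C(C)C)/C=C(\C)OC | intermediate
9 | (2E,8Z,10E)-11-methoxy-3,7,7-trimethyl-9-(triisopropylsilyloxy)dodeca-2,8,10-trien-1-ol | OC/C=C(\C)CCCC(C)(C)/C=C(\O[Si](C(C)C)(C(C)C)C(C)C)/C=C(\C)OC | intermediate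
10 | (2E,8Z,10E)-11-methoxy-3,7,7-trimethyl-9-(triisopropylsilyloxy)dodeca-2,8,10-trienal | O=C/C=C(\C)CCCC(C)(C)/C=C(\O[Si](C(C)C)(C(C)C)C(C)C)/C=C(\C)OC | intermediate
11 | 8β-methoxy-6-(triisopropylsilyloxy)drim-6-en-11-al (5α-H, 9β-CHO, 10β-CH3; C8 drawn for the endo adduct) | O=C[C@@H]1[C@@]2(C)CCCC(C)(C)[C@@H]2C(O[Si](C(C)C)(C(C)C)C(C)C)=C[C@]1(C)OC | intermediate
12 | (11E)-8β-methoxy-6-(triisopropylsilyloxy)-14,15-dinorlabda-6,11-dien-13-one | CC(=O)/C=C/[C@@H]1[C@@]2(C)CCCC(C)(C)[C@@H]2C(O[Si](C(C)C)(C(C)C)C(C)C)=C[C@]1(C)OC | intermediate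
13 | 8β-methoxy-6-(triisopropylsilyloxy)-14,15-dinorlabd-6-en-13-one | CC(=O)CC[C@@H]1[C@@]2(C)CCCC(C)(C)[C@@H]2C(O[Si](C(C)C)(C(C)C)C(C)C)=C[C@]1(C)OC | intermediate
14 | (13R)-13,14-epoxy-8β-methoxy-6-(triisopropylsilyloxy)-15-norlabd-6-ene | C1O[C@]1(C)CC[C@@H]2[C@@]3(C)CCCC(C)(C)[C@@H]3C(O[Si](C(C)C)(C(C)C)C(C)C)=C[C@]2(C)OC | intermediate
15 | (13R)-8β-methoxy-6-(triisopropylsilyloxy)labda-6,14-dien-13-ol | C=C[C@](C)(O)CC[C@@H]1[C@@]2(C)CCCC(C)(C)[C@@H]2C(O[Si](C(C)C)(C(C)C)C(C)C)=C[C@]1(C)OC | intermediate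
16 | (13R)-13-hydroxylabda-7,14-dien-6-one | C=C[C@](C)(O)CC[C@@H]1[C@@]2(C)CCCC(C)(C)[C@@H]2C(=O)C=C1C | intermediate
17 | (13R)-7α,8α-epoxy-13-hydroxylabd-14-en-6-one | C=C[C@](C)(O)CC[C@@H]1[C@@]2(C)CCCC(C)(C)[C@@H]2C(=O)[C@H]3O[C@@]13C | intermediate
18 | (13R)-8α,13-dihydroxylabd-14-en-6-one | C=C[C@](C)(O)CC[C@@H]1[C@@]2(C)CCCC(C)(C)[C@@H]2C(=O)C[C@@]1(C)O | intermediate (not isolated)
19 | (13R)-labd-14-ene-6α,8α,13-triol | C=C[C@](C)(O)CC[C@@H]1[C@@]2(C)CCCC(C)(C)[C@@H]2[C@@H](O)C[C@@]1(C)O | intermediate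
20 | (Z)-2-methylbut-2-enoic acid (angelic acid) | C/C=C(/C)C(=O)O | starting material
21 | (Z)-2-methylbut-2-enoic 2,4,6-trichlorobenzoic anhydride | C/C=C(/C)C(=O)OC(=O)c1c(Cl)cc(Cl)cc1Cl | intermediate (not isolated)
22 | (13R)-8α,13-dihydroxylabd-14-en-6α-yl (Z)-2-methylbut-2-enoate | C=C[C@](C)(O)CC[C@@H]1[C@@]2(C)CCCC(C)(C)[C@@H]2[C@@H](OC(=O)/C(C)=C\C)C[C@@]1(C)O | target

**Count.** Total: 15 steps. Longest linear sequence: 14 steps (steps 2–15, from methyl geranate 4).

**Steps most likely to fail**

Step 7. The hindered β,β-disubstituted enal may react too slowly at low temperature, the acidic catalyst may cleave the silyl dienol ether before cycloaddition, or facial selectivity may be poor. The fallback sets out from 10 and comes back at 11. Uncatalysed thermal cycloaddition (toluene, 100 °C, 2,6-di-tert-butyl-4-methylphenol) should give 11 as the racemate, that is together with its enantiomer ent-11 F1. NaBH4 (MeOH/THF, 0 °C) reduces both to 8β-methoxy-6-(triisopropylsilyloxy)drim-6-en-11-ol F2 and its enantiomer ent-alcohol F3. Esterification with (S)-2-methoxy-2-phenylacetic acid (N,N′-dicyclohexylcarbodiimide, 4-(dimethylamino)pyridine, CH2Cl2) gives the diastereomeric esters (S)-O-methylmandelate of the wanted alcohol F4 and (S)-O-methylmandelate of the enantiomeric alcohol F5, which are separated by chromatography. K2CO3 in MeOH returns F2 from F4, and Dess–Martin periodinane with pyridine oxidises it to 11.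

Step 8. Addition to an aldehyde flanked by two quaternary carbons may be slow, and enolisation may epimerise C9. The fallback sets out from 11 and comes back at 12. The smaller and more reactive lithium enolate of acetone (acetone, LiN(i-Pr)2, THF, −78 °C) adds to the aldehyde to give the β-hydroxy ketone aldol adduct F6 (mixture at C11). Mesylation and elimination (CH3SO2Cl, Et3N, CH2Cl2, 0 °C → rt) then give 12.

Step 15. The activated angelate may isomerise from Z to E (tiglate), and acylation of the 6α-hydroxyl, which is crowded by the 4α-methyl group, may be slow. The fallback sets out from 19 and ends at 22. The 6α-hydroxyl is acylated with 2-[bis(2,2,2-trifluoroethoxy)phosphoryl]propanoic acid (N,N′-dicyclohexylcarbodiimide, 4-(dimethylamino)pyridine, CH2Cl2) to give the phosphonopropionate ester F7. A Z-selective Still–Gennari olefination with acetaldehyde (KN(SiMe3)2 in excess, 18-crown-6, THF, −78 °C) then builds the angelate double bond on the molecule and gives 22.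

**Further compounds**

F1 | step 7 | ent-11, enantiomer of 8β-methoxy-6-(triisopropylsilyloxy)drim-6-en-11-al | O=C[C@H]1[C@]2(C)CCCC(C)(C)[C@H]2C(O[Si](C(C)C)(C(C)C)C(C)C)=C[C@@]1(C)OC
F2 | step 7 | 8β-methoxy-6-(triisopropylsilyloxy)drim-6-en-11-ol | OC[C@@H]1[C@@]2(C)CCCC(C)(C)[C@@H]2C(O[Si](C(C)C)(C(C)C)C(C)C)=C[C@]1(C)OC
F3 | step 7 | enantiomer of F2 | OC[C@H]1[C@]2(C)CCCC(C)(C)[C@H]2C(O[Si](C(C)C)(C(C)C)C(C)C)=C[C@@]1(C)OC
F4 | step 7 | (S)-2-methoxy-2-phenylacetate of F2 | CO[C@H](C(=O)OC[C@@H]1[C@@]2(C)CCCC(C)(C)[C@@H]2C(O[Si](C(C)C)(C(C)C)C(C)C)=C[C@]1(C)OC)c1ccccc1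
F5 | step 7 | (S)-2-methoxy-2-phenylacetate of F3 | CO[C@H](C(=O)OC[C@H]1[C@]2(C)CCCC(C)(C)[C@H]2C(O[Si](C(C)C)(C(C)C)C(C)C)=C[C@@]1(C)OC)c1ccccc1
F6 | step 8 | 11-hydroxy-8β-methoxy-6-(triisopropylsilyloxy)-14,15-dinorlabd-6-en-13-one (C11 epimers) | CC(=O)CC(O)[C@@H]1[C@@]2(C)CCCC(C)(C)[C@@H]2C(O[Si](C(C)C)(C(C)C)C(C)C)=C[C@]1(C)OC
F7 | step 15 | (13R)-8α,13-dihydroxylabd-14-en-6α-yl 2-[bis(2,2,2-trifluoroethoxy)phosphoryl]propanoate | C=C[C@](C)(O)CC[C@@H]1[C@@]2(C)CCCC(C)(C)[C@@H]2[C@@H](OC(=O)C(C)P(=O)(OCC(F)(F)F)OCC(F)(F)F)C[C@@]1(C)O
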